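I began with the easy step, the substrate lost, because that needs no picture of what happens next. At 360 min, Sunday's flask held 70.4% of its charge and Thursday's 70.6%, although partner and concentration differed, so I used one first-order clock per temperature. Sunday's reading gave 9.75 × 10⁻⁴ min⁻¹; Saturday's at 50.0 min gave 0.0222 min⁻¹, a factor of 22.7, which I stretched as a straight line in the logarithm.

| setting | Sunday's | Saturday's | Thursday's | oak | larch | elm | birch |
|---|---|---|---|---|---|---|---|
| substrate | 0.61 M | 0.61 M | 1.2 M | 0.61 M | 0.61 M | 0.61 M | 0.61 M |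
| partner | 0.60 equiv | 0.90 equiv | 1.2 equiv | 1.20 equiv | 1.20 equiv | 1.20 equiv | 1.20 equiv |
| temperature | 32 °C | 60 °C | 32 °C | 70 °C | 45 °C |  | 20 °C |
| remark | run made earlier | run made earlier | run made earlier |  |  | at 70 °C until 25 min, from then on at 20 °C |  |
| time |  |  |  | 80 min | 80 min | 80 min | 80 min |

| run | time / min | target / % | substrate / % |
|---|---|---|---|
| Sunday's | 20.0 | 1.0 | 97.7 |
| Sunday's | 60.0 | 2.1 | 94.7 |
| Sunday's | 120 | 8.1 | 89.6 |
| Sunday's | 180 | 12.2 | 84.3 |
| Sunday's | 240 | 16.9 | 79.0 |
| Sunday's | 300 | 21.3 | 75.0 |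
| Sunday's | 360 | 24.7 | 70.4 |
| Saturday's | 15.0 | 23.0 | 72.2 |
| Saturday's | 30.0 | 36.2 | 52.4 |
| Saturday's | 50.0 | 41.0 | 33.0 |
| Saturday's | 60.0 | 40.9 | 27.6 |
| Saturday's | 80.0 | 38.0 | 16.7 |
| Saturday's | 90.0 | 36.0 | 13.5 |
| Thursday's | 40.0 | 1.8 | 96.8 |
| Thursday's | 90.0 | 6.3 | 90.9 |
| Thursday's | 180 | 11.4 | 84.1 |
| Thursday's | 300 | 18.7 | 75.1 |
| Thursday's | 360 | 22.1 | 70.6 |

(scatter of a reading: 0.5 percentage points)



* the flask that comes out highest in amount of target, in percent of the substrate charged, or "all alike" when all lie within 1.5 percentage points (oak / larch / elm / birch / all alike)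
* target at the end, in percent of the substrate charged, oak
* target at the end, in percent of the substrate charged, larch
* target at the end, in percent of the substrate charged, elm
* target at the end, in percent of the substrate charged, birch

The quantity I carried was the lives spent, L, the number of first-order substrate lifetimes a flask has run, for elm's hot stretch 1.69. Target, as a fraction of the charge, has two extremes that I could solve in my head:

never passing on: 1 − exp(−L)

passing on exactly as fast as it forms, the symmetric case: L·exp(−L), with its top at L = 1 and height 36.8%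

At a top, inflow equals outflow, so the rate ratio equals substrate over target. Saturday's flask read 0.805 at its highest reading of target, and that 41.0% stood nearer the symmetric value than the other extreme. I assumed that ratio held at each temperature.

oak: L = 5.41

larch: L = 0.333

birch: L = 0.0204

So I put oak far past the top, above 2.41%; larch between 23.9% and 28.3%; and birch near 2.02%. By my reckoning, elm's cold stretch added 0.0141 lives, far fewer than its hot stretch. Saturday reached elm's lives near 80.0 min, reading 38.0%, so I expected about that, and elm highest.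

The forecast named elm: oak 10%, larch 25%, elm 41%, birch 1.5%, on the ground that elm “is essentially frozen, so it comes out highest”. Its elm stood above my 38.0%.

Elm did come out highest, at 39.9%, with oak 11.9%, larch 23.8% and birch 0.497%. Elm held 39.9% target at 25.0 min, the change, and 39.9% at 80.0 min. My 1.69 lives promised 18.5% substrate for the change, and at 25.0 min elm held 22.3%.

    substrate → intermediate A (k = 0.00100 s⁻¹, Ea = 95.0 kJ mol⁻¹)
    partner + intermediate A ⇌ intermediate B (K = 0.470 M⁻¹, k = 0.0180 M⁻¹ s⁻¹, Ea = 61.0 kJ mol⁻¹, ΔH = 21.0 kJ mol⁻¹)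
    partner + intermediate A ⇌ intermediate C (K = 57.0 M⁻¹, k = 0.00220 M⁻¹ s⁻¹, Ea = 81.0 kJ mol⁻¹, ΔH = −13.0 kJ mol⁻¹)
    target ⇌ isomer of the product (K = 15.0, k = 7.70 × 10⁻⁴ s⁻¹, Ea = 98.0 kJ mol⁻¹, ΔH = −31.0 kJ mol⁻¹)
    intermediate A → target (k = 0.0530 s⁻¹, Ea = 95.0 kJ mol⁻¹)
    (constants at 70 °C)

A repeat of birch at 35 °C runs 0.109 lives, which promises 89.7% substrate left and about 9.77% target. That flask gave 90% substrate and 7.80% target, with 1.63% in intermediate A.

(The numbers in the tables come from a simulation with constants of no real substance, noise included.)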